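All runs come from a simulation with made-up constants.

- Slowness was your hunch for the noon run's lower plateau, and you asked for a quick number. I checked that first, and it did not fit: by 2.00 min the noon run stood 1.1 percentage points below its last reading.

all flasks: gas 9.8 mM (held)

|  | substrate | remark | time |
|---|---|---|---|
| dusk | 0.18 M | run made earlier |  |
| noon | 0.88 M | run made earlier |  |
| north-west | 0.14 M |  | 5.0 min |
| south-west | 0.60 M |  | 2.5 min |

| run | time / min | target / % |
|---|---|---|
| dusk | 0.250 | 29.5 |
| dusk | 0.833 | 53.0 |
| dusk | 1.33 | 60.3 |
| dusk | 2.00 | 63.7 |
| dusk | 3.00 | 63.8 |
| dusk | 4.00 | 64.4 |
| dusk | 5.00 | 64.7 |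
| noon | 0.667 | 36.9 |
| noon | 1.33 | 48.1 |
| noon | 2.00 | 51.9 |
| noon | 3.00 | 53.2 |
| noon | 4.00 | 52.7 |
| noon | 5.00 | 53.0 |

(standard deviation of a reading: 0.3 percentage points)

* which one finishes higher in amount of target, in percent of the substrate charged ("neither" within 2 percentage points) (north-west / south-west / neither)
* amount of target at the end, in percent of the substrate charged, north-west
* amount of target at the end, in percent of the substrate charged, south-west

- at the start none of reagent is dissolved
- the analysis behind the earlier runs scatters by 0.3 percentage points, standard deviation
- steps under discussion: substrate <-> intermediate + leaving ligand; reagent + intermediate -> target; gas <-> reagent; intermediate -> side product A; substrate + leaving ligand -> side product B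

- Substrate frees leaving ligand and intermediate, reagent turns intermediate into target, and ligand can attack substrate to give side product B.
- So I counted free ligand as target minus side product B. I set side product A aside, which made those two products add up to the charge.
- The last readings then gave 0.0529 M of ligand at dusk and 0.0528 M at noon, though noon held 4.89 times the substrate.
- I took their mean, 0.0529 M, as the ligand ceiling, the free ligand at which its making and its loss balance. I treated it as a level that ligand approaches during a run, not one it holds throughout.
- With a charge above the ceiling, the target share is the mean of one and the ratio of ceiling to charge.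
- I therefore reckoned 68.9% for north-west and 54.4% for south-west. I counted south-west as nearly finished at 2.5 min, going by noon's pace.
- The forecast also named north-west, but with a narrower gap than mine, 65.6% against 56.4%, on the ground that “selectivity falls as concentration rises”.
- The flasks gave 67.8% in north-west and 54.0% in south-west, so north-west finished higher.

    substrate ⇌ intermediate + leaving ligand (K = 1.20 × 10⁻⁵ M, k = 0.0460 s⁻¹)
    reagent + intermediate → target (k = 11000 M⁻¹ s⁻¹)
    gas ⇌ reagent, rate k3*(csat - [reagent]) (kL = 6.50 s⁻¹)
    intermediate → side product A (k = 0.0880 s⁻¹)
    substrate + leaving ligand → side product B (k = 0.280 M⁻¹ s⁻¹)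

- North-west ended with 0.0501 M of ligand and south-west with 0.0550 M, around the ceiling of 0.0529 M, while side product A stood at 0.0584% in north-west. At 0.238 min, north-west made ligand 2.17 times faster than it used it. It finished with 67.8% of target against 32.1% of side product B. A neighbouring flask, like north-west but charged with 0.035 M of substrate, 0.662 of the ceiling, gave 87.6% of target and held 0.0264 M of ligand.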